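**Retrosynthetic overview**

1. Ring numbering used below: C1 = carbinol carbon, C2 = CH(CH3), C3–C5 = the three CH2, C6 = C(CH3)2. Late disconnections: the acetate; the diene bond between a (Z)-iodo-olefin and a stannylvinyl butenolide (Stille); the (Z)-iodo allylic alcohol by copper-catalysed carbomagnesiation of propargyl alcohol; the (E)-trisubstituted olefin by zirconium-catalysed carboalumination of a terminal alkyne and opening of oxirane.
2. That alkyne comes from a spiro γ-lactone, which already holds the cyclohexane, the C1–O bond and both stereocentres.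
3. Key disconnection: C2–C3 of the carbocycle, closed by an enantioselective gold-catalysed 6-endo-dig cyclisation of an achiral, acyclic 1,5-enyne acid, in which the carboxyl group closes the lactone on C1 in the same operation (ring, C–O bond, C1 and C2 in one step).
4. Enabling feature: C1 is fully substituted and sits between C6 (C(CH3)2) and C2 (CH(CH3)), so an (E)-C1=C2 olefin is nucleophilic at C2 and cationic at C1. C6, which bears no hydrogen, holds the alkyne (future C3–C4) in a 1,5-relationship to that olefin, and the C1 side chain is kept at the acid oxidation level to trap the cation as a temporary spiro lactone.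
5. Ring order: cyclohexene and temporary γ-lactone together (step 6); the lactone is opened in steps 8–9; the butenolide ring is brought in intact.

Key step: step 6

Remark: the bisphosphine antipode that delivers the (5R,6S) lactone is the one used on gold; the sense of induction is fixed in the first run.

**Route**

Step 1
Reactants: 1 isobutyronitrile; 2 3-bromo-1-(trimethylsilyl)prop-1-yne
Product: 4 2,2-dimethyl-5-(trimethylsilyl)pent-4-ynenitrile, via lithiated isobutyronitrile 3 (not isolated)
Conditions: LiN(i-Pr)2 (LDA, commercial solution), THF, –78 °C; then 2, –78 °C → rt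
Reagents that add atoms: none
Why: Nitrile α-anion alkylation (SN2 at the propargylic bromide, the silyl cap suppressing SN2' and acetylide chemistry) should build the quaternary gem-dimethyl carbon that becomes ring carbon C6.

Step 2
Reactants: 4 2,2-dimethyl-5-(trimethylsilyl)pent-4-ynenitrile
Product: 6 4,4-dimethyl-7-(trimethylsilyl)hept-6-yn-3-one, via bromomagnesium ketiminate 5 (not isolated)
Conditions: EtMgBr, CuBr·SMe2 (5 mol%), THF, reflux; then 1 M HCl, rt
Reagents that add atoms: ethylmagnesium bromide, CC[Mg]Br; water, O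
Why: Grignard addition to the hindered nitrile stops at the magnesium ketiminate, whose acid hydrolysis should give the ethyl ketone while the alkynylsilane survives dilute acid.

Step 3
Reactants: 6 4,4-dimethyl-7-(trimethylsilyl)hept-6-yn-3-one
Product: 8 (2Z)-4,4-dimethyl-7-(trimethylsilyl)hept-2-en-6-yn-3-yl trifluoromethanesulfonate, via lithium (Z)-enolate 7 (not isolated)
Conditions: LDA, THF, –78 °C; PhNTf2, –78 → 0 °C
Reagents that add atoms: N-phenylbis(trifluoromethanesulfonimide), O=S(=O)(N(c1ccccc1)S(=O)(=O)C(F)(F)F)C(F)(F)F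
Why: Kinetic deprotonation of an ethyl tert-alkyl ketone is expected to give the Z-enolate almost exclusively (the methyl group avoids the tert-alkyl group), and O-triflation fixes this geometry in the enol triflate.

Step 4
Reactants: 8 (2Z)-4,4-dimethyl-7-(trimethylsilyl)hept-2-en-6-yn-3-yl trifluoromethanesulfonate; 9 (3-ethoxy-3-oxopropyl)zinc bromide
Product: 10 ethyl (4E)-4-ethylidene-5,5-dimethyl-8-(trimethylsilyl)oct-7-ynoate
Conditions: Pd(PPh3)4 (5 mol%), THF, 50 °C
Reagents that add atoms: none
Why: Negishi sp2–sp3 cross-coupling of the enol triflate with the zinc homoenolate proceeds with retention, so the ester arm should end up cis to the methyl group and the quaternary carbon trans to it, which is the (E)-olefin geometry the key step needs.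

Step 5
Reactants: 10 ethyl (4E)-4-ethylidene-5,5-dimethyl-8-(trimethylsilyl)oct-7-ynoate
Product: 11 (4E)-4-ethylidene-5,5-dimethyloct-7-ynoic acid
Conditions: LiOH·H2O, THF/H2O, rt → 40 °C; then 1 M HCl to pH 4, 0 °C
Reagents that add atoms: lithium hydroxide, [Li+].[OH-]
Why: Saponification of the ethyl ester and hydroxide-mediated protiodesilylation of the alkynylsilane should occur in the same pot without touching the trisubstituted olefin, the cold, brief acidification avoiding protolactonisation.

Step 6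
Reactants: 11 (4E)-4-ethylidene-5,5-dimethyloct-7-ynoic acid
Product: 12 (5R,6S)-6,10,10-trimethyl-1-oxaspiro[4.5]dec-7-en-2-one
Conditions: (DTBM-MeO-BIPHEP)(AuCl)2 (3 mol%; whichever enantiomer leads to the (5R,6S) lactone), AgSbF6 (3 mol%), m-xylene, rt (–20 °C if needed)
Reagents that add atoms: none
Why: The cationic monovalent gold centre π-activates the terminal alkyne, the trisubstituted olefin attacks the alkyne terminus through its ethylidene carbon (ring C2 to ring C3) while positive charge builds at the fully substituted olefin carbon (ring C1), the carboxylic acid captures that carbon from the face opposite to the new C–C bond, and protodeauration of the alkenylgold releases the cyclohexene and the catalyst. The closest known reaction type is the gold-catalysed 6-endo-dig carbocyclisation of 1,5-enynes terminated by a tethered oxygen nucleophile, for which chiral bisphosphine digold catalysts are known to give high enantioselectivity. The carbocycle closes 6-endo-dig at the alkyne (6-endo-trig at the olefin) and the lactone closes 5-exo onto the cationic carbon, the two rings sharing only C1 (spiro). The relative configuration at C1 and C2 follows stereospecifically from the (E)-olefin geometry through anti addition of carbon and oxygen across the double bond (oxygen trans to the C2 methyl group), and the absolute configuration is set by the chiral bisphosphine, which differentiates the enantiotopic olefin faces in the C–C bond-forming event. The step needs six-membered rather than five-membered closure and capture before the cyclopropyl gold carbene-like intermediate can rearrange: the first is secured by the substitution pattern (the cation must sit on the fully substituted C1, not on the secondary C2), the second by the carboxyl group held three atoms from C1 and by the gem-dimethyl carbon C6, which has no hydrogen to lose and compresses the chain (Thorpe–Ingold effect).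

Step 7
Reactants: 12 (5R,6S)-6,10,10-trimethyl-1-oxaspiro[4.5]dec-7-en-2-one
Product: 13 (5R,6S)-6,10,10-trimethyl-1-oxaspiro[4.5]decan-2-one
Conditions: H2 (1 atm), PtO2 (3 mol%), EtOAc, rt
Reagents that add atoms: none
Why: Heterogeneous hydrogenation of the cis-disubstituted ring olefin forms no new stereocentre, and platinum is chosen over palladium to limit double-bond migration toward the C6 stereocentre of the spirocycle.

Step 8
Reactants: 13 (5R,6S)-6,10,10-trimethyl-1-oxaspiro[4.5]decan-2-one
Product: 14 (5R,6S)-6,10,10-trimethyl-1-oxaspiro[4.5]decan-2-ol (lactol, both anomers)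
Conditions: i-Bu2AlH, CH2Cl2, –78 °C; aq. Rochelle salt
Reagents that add atoms: none
Why: Half-reduction of a γ-lactone at low temperature should stop at the lactol because the aluminium hemiacetal is stable until work-up.

Step 9
Reactants: 14 (5R,6S)-6,10,10-trimethyl-1-oxaspiro[4.5]decan-2-ol
Product: 16 (1R,2S)-1-(but-3-yn-1-yl)-2,6,6-trimethylcyclohexan-1-ol, via hydroxy aldehyde 15 (not isolated)
Conditions: dimethyl (1-diazo-2-oxopropyl)phosphonate, K2CO3, MeOH, 0 °C → rt
Reagents that add atoms: dimethyl (1-diazo-2-oxopropyl)phosphonate, CC(=O)C(=[N+]=[N-])P(=O)(OC)OC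
Why: Seyferth–Gilbert homologation in the Ohira–Bestmann variant acts on the open hydroxy aldehyde tautomer of the lactol under mild base and cannot disturb either stereocentre (C1 bears no hydrogen, C2 is not enolisable).

Step 10
Reactants: 16 (1R,2S)-1-(but-3-yn-1-yl)-2,6,6-trimethylcyclohexan-1-ol
Product: 17 {[(1R,2S)-1-(but-3-yn-1-yl)-2,6,6-trimethylcyclohexyl]oxy}(trimethyl)silane
Conditions: Me3SiOTf, 2,6-lutidine, CH2Cl2, –78 → 0 °C
Reagents that add atoms: trimethylsilyl trifluoromethanesulfonate, C[Si](C)(C)OS(=O)(=O)C(F)(F)F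
Why: Silyl triflate silylation should cap even this hindered tertiary alcohol, which keeps the hydroxyl from quenching the organoaluminium, organolithium and Grignard reagents of the next three steps.

Step 11
Reactants: 17 {[(1R,2S)-1-(but-3-yn-1-yl)-2,6,6-trimethylcyclohexyl]oxy}(trimethyl)silane
Product: 20 (3E)-4-methyl-6-[(1R,2S)-2,6,6-trimethyl-1-(trimethylsilyloxy)cyclohexyl]hex-3-en-1-ol, via alkenyldimethylalane 18 (not isolated), via lithium butyl(dimethyl)alkenylalanate 19 (not isolated)
Conditions: Me3Al, Cp2ZrCl2 (25 mol%), CH2Cl2, rt; volatiles removed; n-BuLi, hexane/THF, –78 → 0 °C; oxirane, 0 °C → rt; aq. NH4Cl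
Reagents that add atoms: trimethylaluminium, C[Al](C)C; oxirane, C1CO1
Why: Negishi zirconium-catalysed carboalumination adds methyl and aluminium syn across the terminal alkyne (methyl to the internal carbon), and the derived alanate opens oxirane with retention at the sp2 carbon, which should set the (E)-trisubstituted olefin.

Step 12
Reactants: 20 (3E)-4-methyl-6-[(1R,2S)-2,6,6-trimethyl-1-(trimethylsilyloxy)cyclohexyl]hex-3-en-1-ol
Product: 21 {[(1R,2S)-1-[(3E)-6-bromo-3-methylhex-3-en-1-yl]-2,6,6-trimethylcyclohexyl]oxy}(trimethyl)silane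
Conditions: CBr4, PPh3, 2,6-lutidine, CH2Cl2, 0 °C
Reagents that add atoms: tetrabromomethane, BrC(Br)(Br)Br
Why: Appel bromination of the primary homoallylic alcohol under buffered, essentially neutral conditions should leave the silyl ether and the olefin untouched.

Step 13
Reactants: 21 {[(1R,2S)-1-[(3E)-6-bromo-3-methylhex-3-en-1-yl]-2,6,6-trimethylcyclohexyl]oxy}(trimethyl)silane; 22 prop-2-yn-1-ol
Product: 26 (2Z,5E)-2-(iodomethylidene)-6-methyl-8-[(1R,2S)-2,6,6-trimethyl-1-(trimethylsilyloxy)cyclohexyl]oct-5-en-1-ol, via Grignard reagent 23 (not isolated), via chloromagnesium prop-2-yn-1-olate 24 (not isolated), via cyclic alkenylmagnesium alkoxide 25 (not isolated)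
Conditions: 21, Mg, THF, 40 °C; separately 22, i-PrMgCl (1.0 equiv), THF, –20 °C; both combined (23 in 1.2-fold excess), CuI (15 mol%), –10 °C → rt; I2, –40 → 0 °C; aq. Na2S2O3/NH4Cl
Reagents that add atoms: iodine, [I][I]
Why: Copper-catalysed anti-carbomagnesiation of the propargylic magnesium alkoxide delivers the alkyl group to the carbon next to CH2O and magnesium to the terminal carbon within a five-membered chelate, so iodinolysis with retention should place iodine cis to CH2OH, which is the (Z)-geometry of the trisubstituted olefin.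

Step 14
Reactants: 26 (2Z,5E)-2-(iodomethylidene)-6-methyl-8-[(1R,2S)-2,6,6-trimethyl-1-(trimethylsilyloxy)cyclohexyl]oct-5-en-1-ol
Product: 27 (1R,2S)-1-[(3E,7Z)-7-(hydroxymethyl)-8-iodo-3-methylocta-3,7-dien-1-yl]-2,6,6-trimethylcyclohexan-1-ol
Conditions: pyridinium p-toluenesulfonate (10 mol%), MeOH, rt
Reagents that add atoms: none
Why: Acid-catalysed methanolysis should remove the trimethylsilyl ether before the sensitive trienyl butenolide is in place.

Step 15
Reactants: 28 4-bromofuran-2(5H)-one; 29 (E)-1,2-bis(tributylstannyl)ethene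
Product: 30 4-[(E)-2-(tributylstannyl)ethenyl]furan-2(5H)-one
Conditions: Pd2(dba)3 (2.5 mol%), AsPh3 (20 mol%), THF, 50 °C; 29 in 2.5-fold excess
Reagents that add atoms: none
Why: Stille coupling of the vinylogous acyl bromide with an excess of the distannane should stop after one coupling and retain the (E)-geometry.

Step 16
Reactants: 27 (1R,2S)-1-[(3E,7Z)-7-(hydroxymethyl)-8-iodo-3-methylocta-3,7-dien-1-yl]-2,6,6-trimethylcyclohexan-1-ol; 30 4-[(E)-2-(tributylstannyl)ethenyl]furan-2(5H)-one
Product: 31 4-[(1E,3Z,7E)-4-(hydroxymethyl)-10-[(1R,2S)-1-hydroxy-2,6,6-trimethylcyclohexyl]-8-methyldeca-1,3,7-trien-1-yl]furan-2(5H)-one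
Conditions: Pd2(dba)3 (5 mol%), AsPh3 (40 mol%), CuI (20 mol%), NMP, rt → 40 °C, dark
Reagents that add atoms: none
Why: Stille sp2–sp2 coupling under neutral conditions proceeds with retention at both partners, so it should give the (1E,3Z)-diene without exposing the butenolide to base, and free hydroxyl groups are tolerated.

Step 17
Reactants: 31 4-[(1E,3Z,7E)-4-(hydroxymethyl)-10-[(1R,2S)-1-hydroxy-2,6,6-trimethylcyclohexyl]-8-methyldeca-1,3,7-trien-1-yl]furan-2(5H)-one
Product: 32 (2Z,5E)-8-[(1R,2S)-1-hydroxy-2,6,6-trimethylcyclohexyl]-6-methyl-2-[(2E)-3-(5-oxo-2,5-dihydrofuran-3-yl)prop-2-en-1-ylidene]oct-5-en-1-yl acetate (CNP0366059.1)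
Conditions: Ac2O, pyridine, CH2Cl2, 0 °C → rt
Reagents that add atoms: acetic anhydride, CC(=O)OC(C)=O
Why: Acetylation should take place only at the primary allylic alcohol, because the tertiary ring alcohol is flanked by a quaternary and a tertiary carbon.

**Compound list**

1 | isobutyronitrile | CC(C)C#N | starting material
2 | 3-bromo-1-(trimethylsilyl)prop-1-yne | C[Si](C)(C)C#CCBr | starting material
3 | lithiated isobutyronitrile (2-lithio-2-methylpropanenitrile) | CC(C)([Li])C#N | intermediate
4 | 2,2-dimethyl-5-(trimethylsilyl)pent-4-ynenitrile | C[Si](C)(C)C#CCC(C)(C)C#N | intermediate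
5 | bromomagnesium ketiminate of 4,4-dimethyl-7-(trimethylsilyl)hept-6-yn-3-one | CCC(=N[Mg]Br)C(C)(C)CC#C[Si](C)(C)C | intermediate
6 | 4,4-dimethyl-7-(trimethylsilyl)hept-6-yn-3-one | CCC(=O)C(C)(C)CC#C[Si](C)(C)C | intermediate
7 | lithium (2Z)-4,4-dimethyl-7-(trimethylsilyl)hept-2-en-6-yn-3-olate | C/C=C(\O[Li])C(C)(C)CC#C[Si](C)(C)C | intermediate
8 | (2Z)-4,4-dimethyl-7-(trimethylsilyl)hept-2-en-6-yn-3-yl trifluoromethanesulfonate | C/C=C(\OS(=O)(=O)C(F)(F)F)C(C)(C)CC#C[Si](C)(C)C | intermediate
9 | (3-ethoxy-3-oxopropyl)zinc bromide | CCOC(=O)CC[Zn]Br | starting material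
10 | ethyl (4E)-4-ethylidene-5,5-dimethyl-8-(trimethylsilyl)oct-7-ynoate | C/C=C(\CCC(=O)OCC)C(C)(C)CC#C[Si](C)(C)C | intermediate
11 | (4E)-4-ethylidene-5,5-dimethyloct-7-ynoic acid | C/C=C(\CCC(=O)O)C(C)(C)CC#C | intermediate
12 | (5R,6S)-6,10,10-trimethyl-1-oxaspiro[4.5]dec-7-en-2-one | O=C1CC[C@@]2(O1)[C@@H](C)C=CCC2(C)C | intermediate
13 | (5R,6S)-6,10,10-trimethyl-1-oxaspiro[4.5]decan-2-one | O=C1CC[C@@]2(O1)[C@@H](C)CCCC2(C)C | intermediate
14 | (5R,6S)-6,10,10-trimethyl-1-oxaspiro[4.5]decan-2-ol (both anomers) | OC1CC[C@@]2(O1)[C@@H](C)CCCC2(C)C | intermediate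
15 | 3-[(1R,2S)-1-hydroxy-2,6,6-trimethylcyclohexyl]propanal | O=CCC[C@@]1(O)[C@@H](C)CCCC1(C)C | intermediate
16 | (1R,2S)-1-(but-3-yn-1-yl)-2,6,6-trimethylcyclohexan-1-ol | C#CCC[C@@]1(O)[C@@H](C)CCCC1(C)C | intermediate
17 | {[(1R,2S)-1-(but-3-yn-1-yl)-2,6,6-trimethylcyclohexyl]oxy}(trimethyl)silane | C#CCC[C@@]1(O[Si](C)(C)C)[C@@H](C)CCCC1(C)C | intermediate
18 | dimethyl{(1E)-2-methyl-4-[(1R,2S)-2,6,6-trimethyl-1-(trimethylsilyloxy)cyclohexyl]but-1-en-1-yl}alane | C[Al](C)/C=C(\C)CC[C@@]1(O[Si](C)(C)C)[C@@H](C)CCCC1(C)C | intermediate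
19 | lithium butyl(dimethyl){(1E)-2-methyl-4-[(1R,2S)-2,6,6-trimethyl-1-(trimethylsilyloxy)cyclohexyl]but-1-en-1-yl}alanate | [Li+].CCCC[Al-](C)(C)/C=C(\C)CC[C@@]1(O[Si](C)(C)C)[C@@H](C)CCCC1(C)C | intermediate
20 | (3E)-4-methyl-6-[(1R,2S)-2,6,6-trimethyl-1-(trimethylsilyloxy)cyclohexyl]hex-3-en-1-ol | OCC/C=C(\C)CC[C@@]1(O[Si](C)(C)C)[C@@H](C)CCCC1(C)C | intermediate
21 | {[(1R,2S)-1-[(3E)-6-bromo-3-methylhex-3-en-1-yl]-2,6,6-trimethylcyclohexyl]oxy}(trimethyl)silane | BrCC/C=C(\C)CC[C@@]1(O[Si](C)(C)C)[C@@H](C)CCCC1(C)C | intermediate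
22 | prop-2-yn-1-ol | C#CCO | starting material
23 | {(3E)-4-methyl-6-[(1R,2S)-2,6,6-trimethyl-1-(trimethylsilyloxy)cyclohexyl]hex-3-en-1-yl}magnesium bromide | Br[Mg]CC/C=C(\C)CC[C@@]1(O[Si](C)(C)C)[C@@H](C)CCCC1(C)C | intermediate
24 | chloromagnesium prop-2-yn-1-olate | C#CCO[Mg]Cl | intermediate
25 | 4-{(3E)-4-methyl-6-[(1R,2S)-2,6,6-trimethyl-1-(trimethylsilyloxy)cyclohexyl]hex-3-en-1-yl}-2,5-dihydro-1,2-oxamagnesole (cyclic alkenylmagnesium alkoxide) | [Mg]1OCC(CC/C=C(\C)CC[C@@]2(O[Si](C)(C)C)[C@@H](C)CCCC2(C)C)=C1 | intermediate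
26 | (2Z,5E)-2-(iodomethylidene)-6-methyl-8-[(1R,2S)-2,6,6-trimethyl-1-(trimethylsilyloxy)cyclohexyl]oct-5-en-1-ol | OC/C(=C\I)CC/C=C(\C)CC[C@@]1(O[Si](C)(C)C)[C@@H](C)CCCC1(C)C | intermediate
27 | (1R,2S)-1-[(3E,7Z)-7-(hydroxymethyl)-8-iodo-3-methylocta-3,7-dien-1-yl]-2,6,6-trimethylcyclohexan-1-ol | OC/C(=C\I)CC/C=C(\C)CC[C@@]1(O)[C@@H](C)CCCC1(C)C | intermediate
28 | 4-bromofuran-2(5H)-one | O=C1C=C(Br)CO1 | starting material
29 | (E)-1,2-bis(tributylstannyl)ethene | CCCC[Sn](CCCC)(CCCC)/C=C/[Sn](CCCC)(CCCC)CCCC | starting material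
30 | 4-[(E)-2-(tributylstannyl)ethenyl]furan-2(5H)-one | O=C1C=C(/C=C/[Sn](CCCC)(CCCC)CCCC)CO1 | intermediate
31 | 4-[(1E,3Z,7E)-4-(hydroxymethyl)-10-[(1R,2S)-1-hydroxy-2,6,6-trimethylcyclohexyl]-8-methyldeca-1,3,7-trien-1-yl]furan-2(5H)-one | OC/C(=C\C=C\C1=CC(=O)OC1)CC/C=C(\C)CC[C@@]1(O)[C@@H](C)CCCC1(C)C | intermediate
32 | (2Z,5E)-8-[(1R,2S)-1-hydroxy-2,6,6-trimethylcyclohexyl]-6-methyl-2-[(2E)-3-(5-oxo-2,5-dihydrofuran-3-yl)prop-2-en-1-ylidene]oct-5-en-1-yl acetate | CC(=O)OC/C(=C\C=C\C1=CC(=O)OC1)CC/C=C(\C)CC[C@@]1(O)[C@@H](C)CCCC1(C)C | target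

**Step count and risks**

Total steps: 17. Longest linear sequence: 16 (steps 1–14, 16 and 17; step 15 makes the coupling partner).

Steps most likely to fail:

1. Step 6 (key step). What may go wrong: insufficient facial discrimination by the chiral digold catalyst on an olefin that is flanked by a quaternary carbon, together with partial diversion of the gold carbenoid into plain cycloisomerisation or acid-catalysed protolactonisation of the γ,δ-unsaturated acid before the C–C bond forms. Fallback (resolution instead of asymmetric catalysis), setting out from 11 and returning at 13: cyclisation with the achiral catalyst Ph3PAuNTf2 (CH2Cl2, rt) should give the racemic unsaturated lactone F1 with the same relative configuration, since the anti addition does not depend on the ligand. Hydrogenation as in step 7 gives the racemic saturated lactone F2. Aminolysis with (S)-1-phenylethylamine and Me3Al (toluene, 60 °C) gives the diastereomeric hydroxy amides, the (1R,2S)-ring amide F3 and the (1S,2R)-ring amide F4, which are separated by chromatography or crystallisation. F3 is relactonised with p-toluenesulfonic acid in toluene at 80 °C, with loss of the amine, and re-enters the route as 13.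

2. Step 13. What may go wrong: protonation of the Grignard reagent by the acetylenic C–H of the alkoxide and sluggish carbomagnesiation with a long, functionalised alkyl group, both of which consume the advanced fragment. Fallback (olefination instead of carbometalation), setting out from 21 and returning at 31: bromide 21 alkylates the sodium salt of methyl bis(2,2,2-trifluoroethyl)phosphonoacetate (NaH, NaI cat., DMF, 50 °C) to give the α-alkylated phosphonate F5. Still–Gennari olefination (KN(SiMe3)2, 18-crown-6, THF, –78 °C) with (2E)-3-(tributylstannyl)prop-2-enal F6, made from commercial (2E)-3-(tributylstannyl)prop-2-en-1-ol with MnO2, should give the (2Z)-dienoate F7, in which the ester is cis to the stannyldienyl arm. Reduction with i-Bu2AlH (CH2Cl2, –78 °C) gives the dienylstannane alcohol F8. Stille coupling of F8 with 28 (Pd2(dba)3, AsPh3, NMP, rt) gives the silyl ether F9. Pyridinium p-toluenesulfonate in MeOH removes the silyl group and gives 31, so that steps 14 and 16 are not needed.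

3. Step 16. What may go wrong: slow transmetalation of the electron-poor stannane 30, with competing protodestannylation, homocoupling and Z-to-E isomerisation of the iodo-olefin on palladium. Fallback (polarity of the coupling reversed), setting out from 27 and returning at 31: 27 is coupled with an excess of 29 (PdCl2(MeCN)2, DMF, rt) to give the electron-rich (1E,3Z)-dienylstannane F10, which then undergoes Stille coupling with the electron-poor bromide 28 (Pd2(dba)3, AsPh3, NMP, rt) to give 31.

**Further compounds**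

F1 | step 6 | racemic (5R,6S)/(5S,6R)-6,10,10-trimethyl-1-oxaspiro[4.5]dec-7-en-2-one | O=C1CC[C@@]2(O1)[C@@H](C)C=CCC2(C)C.O=C1CC[C@]2(O1)[C@H](C)C=CCC2(C)C
F2 | step 6 | racemic (5R,6S)/(5S,6R)-6,10,10-trimethyl-1-oxaspiro[4.5]decan-2-one | O=C1CC[C@@]2(O1)[C@@H](C)CCCC2(C)C.O=C1CC[C@]2(O1)[C@H](C)CCCC2(C)C
F3 | step 6 | 3-[(1R,2S)-1-hydroxy-2,6,6-trimethylcyclohexyl]-N-[(1S)-1-phenylethyl]propanamide | C[C@H](NC(=O)CC[C@@]1(O)[C@@H](C)CCCC1(C)C)c1ccccc1
F4 | step 6 | 3-[(1S,2R)-1-hydroxy-2,6,6-trimethylcyclohexyl]-N-[(1S)-1-phenylethyl]propanamide | C[C@H](NC(=O)CC[C@]1(O)[C@H](C)CCCC1(C)C)c1ccccc1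
F5 | step 13 | methyl (5E)-2-[bis(2,2,2-trifluoroethoxy)phosphoryl]-6-methyl-8-[(1R,2S)-2,6,6-trimethyl-1-(trimethylsilyloxy)cyclohexyl]oct-5-enoate | COC(=O)C(CC/C=C(\C)CC[C@@]1(O[Si](C)(C)C)[C@@H](C)CCCC1(C)C)P(=O)(OCC(F)(F)F)OCC(F)(F)F
F6 | step 13 | (2E)-3-(tributylstannyl)prop-2-enal | O=C/C=C/[Sn](CCCC)(CCCC)CCCC
F7 | step 13 | methyl (2Z,5E)-6-methyl-2-[(2E)-3-(tributylstannyl)prop-2-en-1-ylidene]-8-[(1R,2S)-2,6,6-trimethyl-1-(trimethylsilyloxy)cyclohexyl]oct-5-enoate | COC(=O)/C(=C\C=C\[Sn](CCCC)(CCCC)CCCC)CC/C=C(\C)CC[C@@]1(O[Si](C)(C)C)[C@@H](C)CCCC1(C)C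
F8 | step 13 | (2Z,5E)-6-methyl-2-[(2E)-3-(tributylstannyl)prop-2-en-1-ylidene]-8-[(1R,2S)-2,6,6-trimethyl-1-(trimethylsilyloxy)cyclohexyl]oct-5-en-1-ol | OC/C(=C\C=C\[Sn](CCCC)(CCCC)CCCC)CC/C=C(\C)CC[C@@]1(O[Si](C)(C)C)[C@@H](C)CCCC1(C)C
F9 | step 13 | 4-[(1E,3Z,7E)-4-(hydroxymethyl)-8-methyl-10-[(1R,2S)-2,6,6-trimethyl-1-(trimethylsilyloxy)cyclohexyl]deca-1,3,7-trien-1-yl]furan-2(5H)-one | OC/C(=C\C=C\C1=CC(=O)OC1)CC/C=C(\C)CC[C@@]1(O[Si](C)(C)C)[C@@H](C)CCCC1(C)C
F10 | step 16 | (2Z,5E)-8-[(1R,2S)-1-hydroxy-2,6,6-trimethylcyclohexyl]-6-methyl-2-[(2E)-3-(tributylstannyl)prop-2-en-1-ylidene]oct-5-en-1-ol | OC/C(=C\C=C\[Sn](CCCC)(CCCC)CCCC)CC/C=C(\C)CC[C@@]1(O)[C@@H](C)CCCC1(C)C
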